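Start with one division: substrate charged over catalyst charged, the turnovers each catalyst owes. Eta owes 100, and epsilon owes 100 as well.

| flask | substrate | gas phase | catalyst | remark | time |
|---|---|---|---|---|---|
| oak | 1.2 M | 74 mM (held) | 15 mM | run made earlier |  |
| ash | 2.1 M | 74 mM (held) | 15 mM | run made earlier |  |
| birch | 1.5 M | 74 mM (held) | 9.5 mM | run made earlier |  |
| epsilon | 0.80 M | 74 mM (held) | 8.0 mM |  | 2.5 min |
| eta | 1.5 M | 74 mM (held) | 15 mM |  | 4.0 min |

- oak (time / min: target / %): 0.500: 75.7; 1.00: 82.9; 1.33: 84.0; 2.00: 83.4; 2.50: 83.7; 3.00: 83.7
- ash (time / min: target / %): 0.200: 47.6; 0.500: 68.2; 1.00: 73.9; 1.50: 75.4; 2.00: 75.1; 3.00: 74.6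
- birch (time / min: target / %): 0.500: 58.9; 1.00: 71.1; 1.50: 73.4; 2.50: 74.1; 3.00: 73.3

(scatter of a reading: 0.5 percentage points)

- a species is counted by the substrate in it: one self-condensation product counts as two
- at the start none of the gas is dissolved
- steps under discussion: gas phase <-> dissolved gas; substrate + dissolved gas + catalyst -> catalyst + target; 2 substrate -> self-condensation product

* which one finishes higher in amount of target, in percent of the substrate charged ("neither" within 2 percentage points) (epsilon / eta / neither)
* amount of target at the end, in percent of the substrate charged, epsilon
* amount of target at the end, in percent of the substrate charged, eta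

Why count turnovers? At a fixed level of dissolved gas, target forms as substrate times catalyst and self-condensation product as substrate squared. So at that level, waste per target at any moment goes as substrate present over catalyst, and I take the charges as a stand-in for the whole run. Take as waste whatever of the charge is not target on the plateau, divide it by the target, and scale to 100 turnovers owed. Oak owes 80.0 and reads 83.7 %, which gives 0.243. Used directly for the new flasks, that value predicts 80.4 % of target.

Next, the time. Birch read 73.4 % at 1.50 min and 74.1 % at 2.50 min, about the scatter apart. Epsilon gets 1.40 times the catalyst-times-time of that first birch reading, and eta gets 4.21 times. So I expect both to reach their plateaus.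

The weak link is the constant itself. Ash, owing 140 and reading 75.1 %, gives 0.237. Birch, owing 158, gives 0.226, lower than both. The value drifts down as turnovers rise, so read it on the line from oak to ash at your count. That gives 0.241, the waste rate, an inverse selectivity factor. I commit to 80.6 % for both flasks.

The forecast gives two figures where I gave one: it says neither, with 80.6 % for epsilon and 80.4 % for eta, and adds: “Both runs finish in time”.

Epsilon ends at 81.4 % and eta at 80.7 %, so the answer is neither.

    gas phase ⇌ dissolved gas, rate k1*(csat - [dissolved gas]) (kL = 12.0 /s)
    substrate + dissolved gas + catalyst → catalyst + target (k = 69.0 /M²/s)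
    2 substrate → self-condensation product (k = 0.0120 /M/s)

At the end, epsilon has converted 99.8 % of its substrate and eta 100 %. Read back, the waste rate is 0.229 in epsilon and 0.239 in eta, against my 0.241.

Now take eta's neighbour with 0.0060 M of catalyst, which owes 250 turnovers. The waste rate gives 0.603 of waste per target, so 62.4 % of target. That neighbour computes to 65.4 %, higher than the reckoning.

All runs come from a simulation with made-up constants.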